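The runs come from a simulation with made-up constants; the scatter is artificial.

I decided to watch one number in a repeat of these flasks, the charged L, and to turn it into a share of J before looking at the clock.

| flask | J | L | Z | remark | time |
|---|---|---|---|---|---|
| oak | 0.031 M | 1.1 equiv | 0.010 M | run made earlier |  |
| maple | 0.10 M | 1.6 equiv | 0.010 M | run made earlier |  |
| Monday's | 0.30 M | 0.550 equiv | 0.00500 M |  | 80 min |
| Tuesday's | 0.030 M | 2.20 equiv | 0.00500 M |  | 80 min |
| Saturday's | 0.40 M | 1.10 equiv | 0.0100 M |  | 80 min |
| Wednesday's | 0.20 M | 4.40 equiv | 0.00500 M |  | 80 min |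
| Thursday's | 0.10 M | 4.40 equiv | 0.00500 M |  | 80 min |
| Friday's | 0.10 M | 1.10 equiv | 0.0100 M |  | 80 min |

| run | time / min | G / % | J / % |
|---|---|---|---|
| oak | 4.00 | 3.7 | 67.0 |
| oak | 10.0 | 8.0 | 44.0 |
| oak | 20.0 | 10.9 | 23.0 |
| oak | 30.0 | 13.2 | 11.6 |
| oak | 40.0 | 14.9 | 7.0 |
| maple | 8.00 | 26.5 | 42.7 |
| maple | 15.0 | 36.6 | 22.0 |
| maple | 25.0 | 44.2 | 9.4 |
| maple | 30.0 | 46.7 | 6.3 |
| maple | 40.0 | 46.9 | 3.4 |

(standard deviation of a reading: 0.5 percentage points)

- the flasks by amount of G, in percent of the J charged, highest first, at 80 min (Monday's / Tuesday's / Saturday's / Wednesday's / Thursday's / Friday's)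
- the same order at 15 min (Monday's / Tuesday's / Saturday's / Wednesday's / Thursday's / Friday's)
- the amount of G, in percent of the J charged of the flask you put first, at 80 min
- the amount of G, in percent of the J charged of the flask you put last, at 80 min

- no earlier run changes the charge of Z; that part of a forecast is a guess

In the maple run at 40.0 min, 48.6 % of the lost J stood as G, and at 8.00 min the reading was 46.2 %, so the share hardly moved as J fell. I read this as two paths for J, one in proportion to L and giving G, and one without L. The large term is then the charged L, and the correction is the L spent, one per G, of which the mean over the run has lost half. I named the odds of G (share over remainder) per molar of mean L the capture constant, a selectivity factor: with maple's mean L of 0.137 M it read 6.91 M⁻¹. Oak read 6.00 M⁻¹, lower, so my figures carry that spread, and leaving Z out was a guess.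

The same split gave the clock: from maple's early loss I reckoned a background rate of 0.0505 min⁻¹, to be multiplied by one plus the capture constant times the charged L. I reckoned Tuesday's J half-life at 9.42 min, far below 80 min, so I counted nearly all of its J as lost and took the share as the G at that time.

Solving share and mean L together, I reckoned 84.6 % for Wednesday's, 73.6 % for Thursday's, 67.8 % for Saturday's, 41.5 % for Monday's, 38.5 % for Friday's and 29.8 % for Tuesday's. I kept this order at 15 min, and I reckoned Wednesday's J half-life at the charge at 1.94 min, shorter than Saturday's 3.40 min.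

The forecast, which said “Z probably acts as a catalyst”, gave Wednesday's > Thursday's > Saturday's > Monday's > Friday's > Tuesday's at 80 min and Saturday's > Wednesday's > Thursday's > Friday's > Monday's > Tuesday's at 15 min, with 80 % of G for its first flask and 27 % for its last at 80 min, so its figure for the first flask stood below mine and its order at 15 min differed from mine.

The flasks gave Wednesday's > Thursday's > Saturday's > Monday's > Friday's > Tuesday's at 80 min and Wednesday's > Thursday's > Saturday's > Monday's > Friday's > Tuesday's at 15 min, with 85.1 % of G in the first flask and 29.3 % in the last at 80 min.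

    J → Q (k = 6.80 × 10⁻⁴ s⁻¹)
    L → X (k = 2.93 × 10⁻⁷ s⁻¹)
    J + Z → E (k = 0.0931 M⁻¹ s⁻¹)
    Q ⇌ D (K = 0.470, k = 7.27 × 10⁻⁵ s⁻¹)
    J + L → G (k = 0.00587 M⁻¹ s⁻¹)

Wednesday's G gave back a capture constant of 7.20 M⁻¹ on its own mean L, beside the 6.91 M⁻¹ read from maple. Its neighbour, the same flask with 11.0 equiv of L, I reckoned the same way at 93.6 %. That flask gave 93.0 % of G, and beside it stood 4.04 % of Q, against 9.87 % of Q in Wednesday's.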